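**Plan**

Retrosynthesis: ring C is the butenolide (O1, carbonyl C2, C3 carrying the vinyl arm to ring B, C4–H, ylidene C5) and lies between two halves of similar size. C4, C5 and the exocyclic methine are what a Z-2-en-4-ynoic acid leaves on lactonisation, so cutting C4–C5 and O1–C5 gives a Z-β-iodoacrylic acid carrying ring B and a terminal alkyne ending the ring A polyenyne.
The alkyne half is cut at the central C(sp2)–C(sp2) single bond of its tetraene and at the ring A–alkyne bond; the acid half is cut at the diene single bond, at C–I (from C–Si) and at the ring B–alkyne bond.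
Forward: ketoisophorone gives both antipodes of 4-hydroxyisophorone, and each becomes a cyclohexenyl triflate. Ring A is joined to its chain in steps 4–11, ring B is taken to the iodo acid in steps 15–23, and ring C is closed last, which gives the unprotected target directly.
Stereochemistry: both ring carbinols come from the two antipodes of a Ru transfer-hydrogenation catalyst. In ring B (C1 = CMe2, C3 = CHOH, C5 = C(CH3)OH, C6 = chain-bearing carbon) the C3 hydroxyl directs epoxidation of C5=C6 to its own face and water opens the epoxide at C5 with inversion. Chain geometry comes from the E-enynol, E-selective chromium olefinations and stereoretentive couplings; the Z-ylidene comes from anti oxymetalation.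

Key step: step 24

Assumption: the (S,S)-configured catalyst is taken to give the (S)-carbinol, the alkene playing the part that an aryl group plays in aryl ketones; if the sense is the reverse, the two catalyst antipodes change places between steps 1 and 12.

**Route**

Step 1
Reactants: 1 ketoisophorone (2,6,6-trimethylcyclohex-2-ene-1,4-dione)
Product: 2 (S)-4-hydroxy-2,6,6-trimethylcyclohex-2-en-1-one
Conditions: RuCl(p-cymene)[(S,S)-TsDPEN] (1 mol %), i-PrOH, rt
Reagents that add atoms: none
Why: Noyori-type asymmetric transfer hydrogenation reduces only the C4 carbonyl, since the C1 carbonyl is shielded by the gem-dimethyl and 2-methyl groups, and the chiral ligand selects the carbonyl face so that the single stereocentre of ring A is set as (S).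

Step 2
Reactants: 2 (S)-4-hydroxy-2,6,6-trimethylcyclohex-2-en-1-one
Product: 3 (S)-4-(tert-butyldimethylsilyloxy)-2,6,6-trimethylcyclohex-2-en-1-one
Conditions: TBSCl, imidazole, DMF, 0 °C to rt
Reagents that add atoms: tert-butyldimethylsilyl chloride, CC(C)(C)[Si](C)(C)Cl
Why: Standard silylation of a secondary alcohol gives an ether that is inert to the hydride, enolate, chromium and palladium chemistry of steps 3 to 10 and puts no stereocentre at risk.

Step 3
Reactants: 3 (S)-4-(tert-butyldimethylsilyloxy)-2,6,6-trimethylcyclohex-2-en-1-one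
Product: 5 (R)-4-(tert-butyldimethylsilyloxy)-2,6,6-trimethylcyclohex-1-en-1-yl trifluoromethanesulfonate, via lithium enolate 4 (not isolated)
Conditions: LiBH(s-Bu)3, THF, −78 °C; then PhNTf2, −78 °C to rt
Reagents that add atoms: N-phenylbis(trifluoromethanesulfonimide), O=S(=O)(N(c1ccccc1)S(=O)(=O)C(F)(F)F)C(F)(F)F
Why: Conjugate reduction by the bulky borohydride (1,2-attack is blocked by the groups flanking the carbonyl) gives the tetrasubstituted enolate regiospecifically and O-sulfonylation turns it into the enol triflate, a reductive enol triflation that touches no stereocentre.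

Step 4
Reactants: 5 (R)-4-(tert-butyldimethylsilyloxy)-2,6,6-trimethylcyclohex-1-en-1-yl trifluoromethanesulfonate; 6 (E)-3-methylpent-2-en-4-yn-1-ol
Product: 7 (R,E)-5-[4-(tert-butyldimethylsilyloxy)-2,6,6-trimethylcyclohex-1-en-1-yl]-3-methylpent-2-en-4-yn-1-ol
Conditions: Pd(PPh3)4 (5 mol %), CuI (10 mol %), Et3N, DMF, 50 °C
Reagents that add atoms: none
Why: Sonogashira coupling of a vinyl triflate with a terminal alkyne, a reaction known for hindered 2,6,6-trimethylcyclohexenyl triflates, forms the ring A–alkyne bond without touching the E double bond or the free allylic alcohol.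

Step 5
Reactants: 7 (R,E)-5-[4-(tert-butyldimethylsilyloxy)-2,6,6-trimethylcyclohex-1-en-1-yl]-3-methylpent-2-en-4-yn-1-ol
Product: 8 (R,E)-5-[4-(tert-butyldimethylsilyloxy)-2,6,6-trimethylcyclohex-1-en-1-yl]-3-methylpent-2-en-4-ynal
Conditions: MnO2, CH2Cl2, rt
Reagents that add atoms: none
Why: Activated MnO2 oxidises only the primary allylic alcohol to the conjugated aldehyde (allylic oxidation) and does so without E/Z isomerisation.

Step 6
Reactants: 8 (R,E)-5-[4-(tert-butyldimethylsilyloxy)-2,6,6-trimethylcyclohex-1-en-1-yl]-3-methylpent-2-en-4-ynal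
Product: 9 (R)-tert-butyl({4-[(3E,5E)-6-iodo-3-methylhexa-3,5-dien-1-yn-1-yl]-3,5,5-trimethylcyclohex-3-en-1-yl}oxy)dimethylsilane
Conditions: CrCl2, CHI3, THF/dioxane, 0 °C to rt, dark
Reagents that add atoms: iodoform, IC(I)I
Why: Takai olefination, in which the gem-dichromium reagent from CHI3 and CrCl2 adds to the aldehyde and anti-elimination from the more stable adduct gives the E-vinyl iodide, dioxane raising the E preference, while silyl ether and enyne are inert to divalent chromium.

Step 7
Reactants: 6 (E)-3-methylpent-2-en-4-yn-1-ol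
Product: 11 (E)-3-methyl-5-(trimethylsilyl)pent-2-en-4-yn-1-ol, via O,C-bis(trimethylsilyl) derivative 10 (not isolated)
Conditions: n-BuLi (2.2 equiv), THF, −78 °C; Me3SiCl (2.2 equiv), −78 °C to rt; then 1 M HCl work-up
Reagents that add atoms: chlorotrimethylsilane, C[Si](C)(C)Cl
Why: Double deprotonation, silylation at oxygen and at the alkyne terminus, and hydrolysis of the labile O–Si bond on acidic work-up mask the acetylenic C–H (C-silylation of a terminal alkyne) so that it cannot interfere in steps 9 and 10.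

Step 8
Reactants: 11 (E)-3-methyl-5-(trimethylsilyl)pent-2-en-4-yn-1-ol
Product: 12 (E)-3-methyl-5-(trimethylsilyl)pent-2-en-4-ynal
Conditions: MnO2, CH2Cl2, rt
Reagents that add atoms: none
Why: Allylic oxidation with MnO2 stops at the aldehyde and keeps the E geometry, and the alkynylsilane is untouched.

Step 9
Reactants: 12 (E)-3-methyl-5-(trimethylsilyl)pent-2-en-4-ynal
Product: 13 2-[(1E,3E)-4-methyl-6-(trimethylsilyl)hexa-1,3-dien-5-yn-1-yl]-4,4,5,5-tetramethyl-1,3,2-dioxaborolane
Conditions: CrCl2, LiI, Cl2CHB(pin), THF, rt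
Reagents that add atoms: 2-(dichloromethyl)-4,4,5,5-tetramethyl-1,3,2-dioxaborolane, ClC(Cl)B1OC(C)(C)C(C)(C)O1
Why: Boron variant of the Takai olefination (Takai–Utimoto), in which the boryl-substituted gem-dichromium reagent converts the aldehyde into the E-alkenylboronate under the same anti-elimination control and leaves the silylated enyne untouched.

Step 10
Reactants: 9 (R)-tert-butyl({4-[(3E,5E)-6-iodo-3-methylhexa-3,5-dien-1-yn-1-yl]-3,5,5-trimethylcyclohex-3-en-1-yl}oxy)dimethylsilane; 13 2-[(1E,3E)-4-methyl-6-(trimethylsilyl)hexa-1,3-dien-5-yn-1-yl]-4,4,5,5-tetramethyl-1,3,2-dioxaborolane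
Product: 14 (R)-tert-butyl({4-[(3E,5E,7E,9E)-3,10-dimethyl-12-(trimethylsilyl)dodeca-3,5,7,9-tetraene-1,11-diyn-1-yl]-3,5,5-trimethylcyclohex-3-en-1-yl}oxy)dimethylsilane
Conditions: PdCl2(dppf) (5 mol %), aq K3PO4, THF, rt, dark
Reagents that add atoms: none
Why: Suzuki–Miyaura coupling of an alkenyl iodide with an alkenylboronate forms the central C(sp2)–C(sp2) bond with retention of both double-bond geometries under mild aqueous phosphate, and any alkynylsilane cleaved by the base converges with the product in step 11.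

Step 11
Reactants: 14 (R)-tert-butyl({4-[(3E,5E,7E,9E)-3,10-dimethyl-12-(trimethylsilyl)dodeca-3,5,7,9-tetraene-1,11-diyn-1-yl]-3,5,5-trimethylcyclohex-3-en-1-yl}oxy)dimethylsilane
Product: 15 (R)-4-[(3E,5E,7E,9E)-3,10-dimethyldodeca-3,5,7,9-tetraene-1,11-diyn-1-yl]-3,5,5-trimethylcyclohex-3-en-1-ol
Conditions: Bu4NF, THF, 0 °C to rt, dark
Reagents that add atoms: none
Why: Fluoride cleaves both the Si–O bond and the Si–C(sp) bond (desilylation) and leaves the tetraene and both triple bonds untouched, which frees the terminal alkyne and the ring A hydroxyl for the last step.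

Step 12
Reactants: 1 ketoisophorone (2,6,6-trimethylcyclohex-2-ene-1,4-dione)
Product: 16 (R)-4-hydroxy-2,6,6-trimethylcyclohex-2-en-1-one
Conditions: RuCl(p-cymene)[(R,R)-TsDPEN] (1 mol %), i-PrOH, rt
Reagents that add atoms: none
Why: The same Noyori-type transfer hydrogenation with the mirror-image catalyst reduces the C4 carbonyl from the other face and sets the (R)-carbinol, which becomes C3 of ring B.

Step 13
Reactants: 16 (R)-4-hydroxy-2,6,6-trimethylcyclohex-2-en-1-one
Product: 17 (R)-4-(tert-butyldimethylsilyloxy)-2,6,6-trimethylcyclohex-2-en-1-one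
Conditions: TBSCl, imidazole, DMF, 0 °C to rt
Reagents that add atoms: tert-butyldimethylsilyl chloride, CC(C)(C)[Si](C)(C)Cl
Why: Standard silylation protects the carbinol for the hydride, enolate and palladium chemistry of steps 14 and 15.

Step 14
Reactants: 17 (R)-4-(tert-butyldimethylsilyloxy)-2,6,6-trimethylcyclohex-2-en-1-one
Product: 19 (S)-4-(tert-butyldimethylsilyloxy)-2,6,6-trimethylcyclohex-1-en-1-yl trifluoromethanesulfonate, via lithium enolate 18 (not isolated)
Conditions: LiBH(s-Bu)3, THF, −78 °C; then PhNTf2, −78 °C to rt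
Reagents that add atoms: N-phenylbis(trifluoromethanesulfonimide), O=S(=O)(N(c1ccccc1)S(=O)(=O)C(F)(F)F)C(F)(F)F
Why: Reductive enol triflation as in step 3, in which conjugate hydride addition fixes the enolate regiochemistry and O-sulfonylation gives the tetrasubstituted vinyl triflate with the carbinol stereocentre untouched.

Step 15
Reactants: 19 (S)-4-(tert-butyldimethylsilyloxy)-2,6,6-trimethylcyclohex-1-en-1-yl trifluoromethanesulfonate; 20 ethynyltrimethylsilane
Product: 21 (S)-tert-butyldimethyl({3,5,5-trimethyl-4-[(trimethylsilyl)ethynyl]cyclohex-3-en-1-yl}oxy)silane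
Conditions: PdCl2(PPh3)2 (5 mol %), CuI (10 mol %), Et3N, DMF, 60 °C, sealed tube
Reagents that add atoms: none
Why: Sonogashira coupling of the hindered vinyl triflate with the silyl-capped acetylene forms the ring B–alkyne bond, the cap preventing double coupling.

Step 16
Reactants: 21 (S)-tert-butyldimethyl({3,5,5-trimethyl-4-[(trimethylsilyl)ethynyl]cyclohex-3-en-1-yl}oxy)silane
Product: 22 (S)-4-ethynyl-3,5,5-trimethylcyclohex-3-en-1-ol
Conditions: Bu4NF, THF, rt
Reagents that add atoms: none
Why: Fluoride removes both silyl groups (desilylation) and frees the C3 hydroxyl, which is needed as the directing group in step 17, together with the terminal alkyne.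

Step 17
Reactants: 22 (S)-4-ethynyl-3,5,5-trimethylcyclohex-3-en-1-ol
Product: 23 (1R,3R,6R)-6-ethynyl-1,5,5-trimethyl-7-oxabicyclo[4.1.0]heptan-3-ol (epoxide cis to the hydroxyl)
Conditions: VO(acac)2 (5 mol %), t-BuOOH, CH2Cl2, 0 °C to rt
Reagents that add atoms: tert-butyl hydroperoxide, CC(C)(C)OO
Why: Vanadium-catalysed hydroxyl-directed epoxidation of a cyclic homoallylic alcohol, in which the vanadate ester of the C3 hydroxyl delivers the peroxide oxygen to its own face of the tetrasubstituted C5=C6 bond, so that the new stereocentres C5 and C6 are set with the epoxide cis to the hydroxyl while the terminal alkyne is inert.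

Step 18
Reactants: 23 (1R,3R,6R)-6-ethynyl-1,5,5-trimethyl-7-oxabicyclo[4.1.0]heptan-3-ol
Product: 24 (1R,2S,4R)-1-ethynyl-2,6,6-trimethylcyclohexane-1,2,4-triol
Conditions: HClO4 (5 mol %), THF/H2O (3:1), 0 °C
Reagents that add atoms: water, O
Why: Acid-catalysed epoxide hydrolysis, in which water attacks the protonated epoxide at C5 from the face opposite to the oxygen, because C6 is propargylic (the alkynyl group disfavours positive charge), neopentyl-like and could open only through a chair with three axial groups, so that trans-diaxial (Fürst–Plattner) opening inverts C5, retains C6 and gives the trans-5,6-diol with the C5 hydroxyl trans and the C6 hydroxyl cis to the C3 hydroxyl.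

Step 19
Reactants: 24 (1R,2S,4R)-1-ethynyl-2,6,6-trimethylcyclohexane-1,2,4-triol
Product: 26 (1S,2S,4R)-1-[(E)-2-iodoethenyl]-2,6,6-trimethylcyclohexane-1,2,4-triol, via E-vinylstannane 25 (not isolated)
Conditions: Bu3SnH, PdCl2(PPh3)2 (3 mol %), THF, 0 °C; then I2, CH2Cl2, 0 °C
Reagents that add atoms: iodine, II
Why: Palladium-catalysed hydrostannation adds H and Sn syn across the terminal alkyne with tin on the terminal carbon, away from the crowded tertiary carbinol, and iododestannylation proceeds with retention, which gives the E-vinyl iodide (hydrostannation–iodination) without protection of the three hydroxyl groups.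

Step 20
Reactants: 27 ethyl 3-(trimethylsilyl)propiolate
Product: 28 ethyl (E)-2-(tributylstannyl)-3-(trimethylsilyl)acrylate
Conditions: Bu3SnH, Pd(PPh3)4 (2 mol %), THF, rt
Reagents that add atoms: tributyltin hydride, CCCC[SnH](CCCC)CCCC
Why: Palladium-catalysed hydrostannation of an ynoate is a syn addition that places tin α to the ester, so that hydrogen and tin are cis and the silyl group ends up cis to the ester.

Step 21
Reactants: 26 (1S,2S,4R)-1-[(E)-2-iodoethenyl]-2,6,6-trimethylcyclohexane-1,2,4-triol; 28 ethyl (E)-2-(tributylstannyl)-3-(trimethylsilyl)acrylate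
Product: 29 ethyl (2Z,3E)-2-[(trimethylsilyl)methylidene]-4-[(1S,2S,4R)-1,2,4-trihydroxy-2,6,6-trimethylcyclohexyl]but-3-enoate
Conditions: Pd2(dba)3 (2.5 mol %), AsPh3 (20 mol %), CuI (10 mol %), NMP, 45 °C, dark
Reagents that add atoms: none
Why: Stille coupling of an α-stannylacrylate with an alkenyl iodide, accelerated by AsPh3 and CuI, forms the diene single bond with retention at both partners while the vinylsilane and the free triol are spectators.

Step 22
Reactants: 29 ethyl (2Z,3E)-2-[(trimethylsilyl)methylidene]-4-[(1S,2S,4R)-1,2,4-trihydroxy-2,6,6-trimethylcyclohexyl]but-3-enoate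
Product: 30 ethyl (2Z,3E)-2-(iodomethylidene)-4-[(1S,2S,4R)-1,2,4-trihydroxy-2,6,6-trimethylcyclohexyl]but-3-enoate
Conditions: N-iodosuccinimide, (CF3)2CHOH, 0 °C, dark
Reagents that add atoms: N-iodosuccinimide, O=C1CCC(=O)N1I
Why: Electrophilic ipso-iododesilylation, in which iodonium attacks the silicon-bearing terminus of the diene and the β-silyl cation loses silicon after the shorter rotation, replaces C–Si by C–I with retention and so places iodine cis to the ester, the fluorinated alcohol speeding up the reaction of this electron-poor vinylsilane.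

Step 23
Reactants: 30 ethyl (2Z,3E)-2-(iodomethylidene)-4-[(1S,2S,4R)-1,2,4-trihydroxy-2,6,6-trimethylcyclohexyl]but-3-enoate
Product: 31 (2Z,3E)-2-(iodomethylidene)-4-[(1S,2S,4R)-1,2,4-trihydroxy-2,6,6-trimethylcyclohexyl]but-3-enoic acid
Conditions: LiOH, THF/H2O, 0 °C to rt; then dilute HCl to pH 3
Reagents that add atoms: lithium hydroxide, [Li+].[OH-]
Why: Saponification of the ethyl ester at low temperature (acyl substitution) is expected to spare the vinyl iodide, whose α-carbon carries no hydrogen for elimination, and the E double bond of the arm rules out lactone formation with the ring hydroxyls.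

Step 24
Reactants: 31 (2Z,3E)-2-(iodomethylidene)-4-[(1S,2S,4R)-1,2,4-trihydroxy-2,6,6-trimethylcyclohexyl]but-3-enoic acid; 15 (R)-4-[(3E,5E,7E,9E)-3,10-dimethyldodeca-3,5,7,9-tetraene-1,11-diyn-1-yl]-3,5,5-trimethylcyclohex-3-en-1-ol
Product: 33 target CNP0163979.2 (Z-ylidenebutenolide joining the ring A pentaene-yne chain at C5 and the ring B triol vinyl arm at C3), via Z-enynoic acid 32 (not isolated)
Conditions: PdCl2(PPh3)2 (5 mol %), CuI (10 mol %), Et3N, BHT, degassed DMF, rt, dark
Reagents that add atoms: none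
Why: Divalent palladium is reduced in the flask to zerovalent palladium, which inserts into the C–I bond of 31; the copper acetylide of 15 transmetalates and reductive elimination forms the C4–C5 bond, giving Z-enynoic acid 32 with carboxyl group and alkyne held cis. The triethylammonium carboxylate then adds anti across the metal-coordinated triple bond and protonolysis of the vinyl–metal bond completes the O1–C5 bond and closes ring C. The closest known reaction is the tandem Sonogashira coupling–lactonisation of Z-3-iodopropenoic acids with terminal alkynes. Ring C closes in the 5-exo-dig mode, preferred over 6-endo-dig because the cis carboxylate reaches the proximal alkyne carbon without strain. No stereocentre is formed, and the Z geometry of the exocyclic double bond follows from the anti addition, which leaves the polyene chain cis to O1. The step needs 5-exo regioselectivity and Z selectivity, both secured by the fixed Z geometry of the iodoacrylate, while the hydroxyl groups are too remote to reach the alkyne and the amine base at room temperature in the dark spares the pentaene.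

**Compound list**

1 | ketoisophorone (2,6,6-trimethylcyclohex-2-ene-1,4-dione) | CC1=CC(=O)CC(C)(C)C1=O | starting material
2 | (S)-4-hydroxy-2,6,6-trimethylcyclohex-2-en-1-one | CC1=C[C@@H](O)CC(C)(C)C1=O | intermediate
3 | (S)-4-(tert-butyldimethylsilyloxy)-2,6,6-trimethylcyclohex-2-en-1-one | CC1=C[C@@H](O[Si](C)(C)C(C)(C)C)CC(C)(C)C1=O | intermediate
4 | lithium (R)-4-(tert-butyldimethylsilyloxy)-2,6,6-trimethylcyclohex-1-en-1-olate | CC1=C(O[Li])C(C)(C)C[C@H](O[Si](C)(C)C(C)(C)C)C1 | intermediate
5 | (R)-4-(tert-butyldimethylsilyloxy)-2,6,6-trimethylcyclohex-1-en-1-yl trifluoromethanesulfonate | CC1=C(OS(=O)(=O)C(F)(F)F)C(C)(C)C[C@H](O[Si](C)(C)C(C)(C)C)C1 | intermediate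
6 | (E)-3-methylpent-2-en-4-yn-1-ol | C#C/C(C)=C/CO | starting material
7 | (R,E)-5-[4-(tert-butyldimethylsilyloxy)-2,6,6-trimethylcyclohex-1-en-1-yl]-3-methylpent-2-en-4-yn-1-ol | CC1=C(C#C/C(C)=C/CO)C(C)(C)C[C@H](O[Si](C)(C)C(C)(C)C)C1 | intermediate
8 | (R,E)-5-[4-(tert-butyldimethylsilyloxy)-2,6,6-trimethylcyclohex-1-en-1-yl]-3-methylpent-2-en-4-ynal | CC1=C(C#C/C(C)=C/C=O)C(C)(C)C[C@H](O[Si](C)(C)C(C)(C)C)C1 | intermediate
9 | (R)-tert-butyl({4-[(3E,5E)-6-iodo-3-methylhexa-3,5-dien-1-yn-1-yl]-3,5,5-trimethylcyclohex-3-en-1-yl}oxy)dimethylsilane | CC1=C(C#C/C(C)=C/C=C/I)C(C)(C)C[C@H](O[Si](C)(C)C(C)(C)C)C1 | intermediate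
10 | O,C-bis(trimethylsilyl) derivative of 6 | C[Si](C)(C)C#C/C(C)=C/CO[Si](C)(C)C | intermediate
11 | (E)-3-methyl-5-(trimethylsilyl)pent-2-en-4-yn-1-ol | C[Si](C)(C)C#C/C(C)=C/CO | intermediate
12 | (E)-3-methyl-5-(trimethylsilyl)pent-2-en-4-ynal | C[Si](C)(C)C#C/C(C)=C/C=O | intermediate
13 | 2-[(1E,3E)-4-methyl-6-(trimethylsilyl)hexa-1,3-dien-5-yn-1-yl]-4,4,5,5-tetramethyl-1,3,2-dioxaborolane | C[Si](C)(C)C#C/C(C)=C/C=C/B1OC(C)(C)C(C)(C)O1 | intermediate
14 | (R)-tert-butyl({4-[(3E,5E,7E,9E)-3,10-dimethyl-12-(trimethylsilyl)dodeca-3,5,7,9-tetraene-1,11-diyn-1-yl]-3,5,5-trimethylcyclohex-3-en-1-yl}oxy)dimethylsilane | CC1=C(C#C/C(C)=C/C=C/C=C/C=C(C)/C#C[Si](C)(C)C)C(C)(C)C[C@H](O[Si](C)(C)C(C)(C)C)C1 | intermediate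
15 | (R)-4-[(3E,5E,7E,9E)-3,10-dimethyldodeca-3,5,7,9-tetraene-1,11-diyn-1-yl]-3,5,5-trimethylcyclohex-3-en-1-ol | CC1=C(C#C/C(C)=C/C=C/C=C/C=C(C)/C#C)C(C)(C)C[C@H](O)C1 | intermediate
16 | (R)-4-hydroxy-2,6,6-trimethylcyclohex-2-en-1-one | CC1=C[C@H](O)CC(C)(C)C1=O | intermediate
17 | (R)-4-(tert-butyldimethylsilyloxy)-2,6,6-trimethylcyclohex-2-en-1-one | CC1=C[C@H](O[Si](C)(C)C(C)(C)C)CC(C)(C)C1=O | intermediate
18 | lithium (S)-4-(tert-butyldimethylsilyloxy)-2,6,6-trimethylcyclohex-1-en-1-olate | CC1=C(O[Li])C(C)(C)C[C@@H](O[Si](C)(C)C(C)(C)C)C1 | intermediate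
19 | (S)-4-(tert-butyldimethylsilyloxy)-2,6,6-trimethylcyclohex-1-en-1-yl trifluoromethanesulfonate | CC1=C(OS(=O)(=O)C(F)(F)F)C(C)(C)C[C@@H](O[Si](C)(C)C(C)(C)C)C1 | intermediate
20 | ethynyltrimethylsilane | C#C[Si](C)(C)C | starting material
21 | (S)-tert-butyldimethyl({3,5,5-trimethyl-4-[(trimethylsilyl)ethynyl]cyclohex-3-en-1-yl}oxy)silane | CC1=C(C#C[Si](C)(C)C)C(C)(C)C[C@@H](O[Si](C)(C)C(C)(C)C)C1 | intermediate
22 | (S)-4-ethynyl-3,5,5-trimethylcyclohex-3-en-1-ol | CC1=C(C#C)C(C)(C)C[C@@H](O)C1 | intermediate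
23 | (1R,3R,6R)-6-ethynyl-1,5,5-trimethyl-7-oxabicyclo[4.1.0]heptan-3-ol | C#C[C@]1(O2)C(C)(C)C[C@@H](O)C[C@]12C | intermediate
24 | (1R,2S,4R)-1-ethynyl-2,6,6-trimethylcyclohexane-1,2,4-triol | C#C[C@]1(O)C(C)(C)C[C@@H](O)C[C@]1(C)O | intermediate
25 | (1S,2S,4R)-1-[(E)-2-(tributylstannyl)ethenyl]-2,6,6-trimethylcyclohexane-1,2,4-triol | CCCC[Sn](CCCC)(CCCC)/C=C/[C@]1(O)C(C)(C)C[C@@H](O)C[C@]1(C)O | intermediate
26 | (1S,2S,4R)-1-[(E)-2-iodoethenyl]-2,6,6-trimethylcyclohexane-1,2,4-triol | I/C=C/[C@]1(O)C(C)(C)C[C@@H](O)C[C@]1(C)O | intermediate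
27 | ethyl 3-(trimethylsilyl)propiolate | CCOC(=O)C#C[Si](C)(C)C | starting material
28 | ethyl (E)-2-(tributylstannyl)-3-(trimethylsilyl)acrylate | CCOC(=O)/C(=C\[Si](C)(C)C)[Sn](CCCC)(CCCC)CCCC | intermediate
29 | ethyl (2Z,3E)-2-[(trimethylsilyl)methylidene]-4-[(1S,2S,4R)-1,2,4-trihydroxy-2,6,6-trimethylcyclohexyl]but-3-enoate | CCOC(=O)/C(=C\[Si](C)(C)C)/C=C/[C@]1(O)C(C)(C)C[C@@H](O)C[C@]1(C)O | intermediate
30 | ethyl (2Z,3E)-2-(iodomethylidene)-4-[(1S,2S,4R)-1,2,4-trihydroxy-2,6,6-trimethylcyclohexyl]but-3-enoate | CCOC(=O)/C(=C\I)/C=C/[C@]1(O)C(C)(C)C[C@@H](O)C[C@]1(C)O | intermediate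
31 | (2Z,3E)-2-(iodomethylidene)-4-[(1S,2S,4R)-1,2,4-trihydroxy-2,6,6-trimethylcyclohexyl]but-3-enoic acid | OC(=O)/C(=C\I)/C=C/[C@]1(O)C(C)(C)C[C@@H](O)C[C@]1(C)O | intermediate
32 | Z-enynoic acid (carboxyl group cis to the new alkynyl substituent, ring B vinyl arm on the α-carbon) | CC1=C(C#C/C(C)=C/C=C/C=C/C=C(C)/C#C/C=C(/C=C/[C@]2(O)C(C)(C)C[C@@H](O)C[C@]2(C)O)C(=O)O)C(C)(C)C[C@H](O)C1 | intermediate
33 | CNP0163979.2 | CC1=C(C#C/C(C)=C/C=C/C=C/C=C(C)/C=C2C=C(/C=C/[C@]3(O)C(C)(C)C[C@@H](O)C[C@]3(C)O)C(=O)O/2)C(C)(C)C[C@H](O)C1 | target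

**Count and risks**

Total step count: 24. Longest linear sequence: 12 steps (steps 12–19 and 21–24, from ketoisophorone through ring B); the ring A branch has 9 (steps 1–6, 10, 11, 24).

Steps most likely to fail:

1. Step 18. The epoxide may open in the wrong sense or by a cationic side path: water may enter at the propargylic carbon C6, or the ionising epoxide may shift a ring bond or lose a proton, so that the trans-diol forms with the wrong configuration or in poor amount. The fallback sets out from triflate 19 and returns at vinyl iodide 26. Stille coupling of 19 with Bu3SnCH2OH (Pd(PPh3)4, LiCl, dioxane, heat) gives the allylic alcohol F1. Sharpless asymmetric epoxidation (Ti(Oi-Pr)4, D-(−)-diethyl tartrate, t-BuOOH, CH2Cl2, −20 °C) places the epoxide by reagent control cis to the silyloxy group and gives the epoxy alcohol F2. Opening with benzoic acid mediated by Ti(Oi-Pr)4, which for 2,3-epoxy alcohols takes place at the carbon remote from the carbinol (here C5) with inversion, gives the benzoate diol F3. Oxidation of the primary alcohol (TEMPO, PhI(OAc)2) gives the hydroxy aldehyde F4, Takai olefination (CrCl2, CHI3) gives the E-vinyl iodide benzoate F5, and methanolysis (K2CO3, MeOH) gives the silyl ether F6. Bu4NF then gives 26. The detour replaces steps 15 to 19 and no longer depends on the face selectivity of step 17.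

2. Step 24. Ring closure may stay incomplete or go astray and the unprotected polyene may suffer under the coupling conditions: the carboxylate may fail to add, may add in the 6-endo sense, or the alkyne may homocouple. The fallback sets out from ester 30 and alkyne 15 and comes back to the route at 32 and then 33. Sonogashira coupling of 30 with 15 (Pd(PPh3)4, CuI, Et3N, DMF, rt, dark) gives the ethyl enynoate F7. LiOH in THF/H2O then gives enynoic acid 32, now isolated. AgNO3 (catalytic, acetone, dark) closes ring C by 5-exo-dig lactonisation to 33, monovalent silver being a known catalyst for the conversion of Z-enynoic acids into Z-ylidenebutenolides.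

3. Step 14 (and its mirror image, step 3). Hydride may add to the carbonyl group instead of the β-carbon, or the hindered tetrasubstituted enolate may be sulfonylated incompletely. The fallback sets out from enone 17 and returns at triflate 19. Hydrogenation (H2, Pd/C, EtOAc) gives the saturated ketone F8 as a mixture of epimers at the methyl-bearing carbon. Both epimers converge on deprotonation with LiN(i-Pr)2 at the only α-hydrogen and trapping with PhNTf2, which gives 19. The same two operations take enone 3 through the enantiomeric ketone F9 to triflate 5.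

**Further compounds**

F1 | step 18 | [(S)-4-(tert-butyldimethylsilyloxy)-2,6,6-trimethylcyclohex-1-en-1-yl]methanol | CC1=C(CO)C(C)(C)C[C@@H](O[Si](C)(C)C(C)(C)C)C1
F2 | step 18 | epoxy alcohol, 5,6-epoxide cis to the silyloxy group, hydroxymethyl on C6 | OC[C@]1(O2)C(C)(C)C[C@@H](O[Si](C)(C)C(C)(C)C)C[C@]12C
F3 | step 18 | benzoate diol, C5 benzoate trans to the C6 hydroxyl, hydroxymethyl on C6 | OC[C@]1(O)C(C)(C)C[C@@H](O[Si](C)(C)C(C)(C)C)C[C@]1(C)OC(=O)c1ccccc1
F4 | step 18 | hydroxy aldehyde, formyl on C6, C5 benzoate | O=C[C@]1(O)C(C)(C)C[C@@H](O[Si](C)(C)C(C)(C)C)C[C@]1(C)OC(=O)c1ccccc1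
F5 | step 18 | E-vinyl iodide, C5 benzoate, C3 silyl ether | I/C=C/[C@]1(O)C(C)(C)C[C@@H](O[Si](C)(C)C(C)(C)C)C[C@]1(C)OC(=O)c1ccccc1
F6 | step 18 | C3 tert-butyldimethylsilyl ether of 26 | I/C=C/[C@]1(O)C(C)(C)C[C@@H](O[Si](C)(C)C(C)(C)C)C[C@]1(C)O
F7 | step 24 | ethyl ester of Z-enynoic acid 32 | CC1=C(C#C/C(C)=C/C=C/C=C/C=C(C)/C#C/C=C(/C=C/[C@]2(O)C(C)(C)C[C@@H](O)C[C@]2(C)O)C(=O)OCC)C(C)(C)C[C@H](O)C1
F8 | step 14 | (4S)-4-(tert-butyldimethylsilyloxy)-2,2,6-trimethylcyclohexan-1-one, both C6 epimers | CC1C[C@H](O[Si](C)(C)C(C)(C)C)CC(C)(C)C1=O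
F9 | step 14 | (4R)-4-(tert-butyldimethylsilyloxy)-2,2,6-trimethylcyclohexan-1-one, both C6 epimers, for step 3 | CC1C[C@@H](O[Si](C)(C)C(C)(C)C)CC(C)(C)C1=O
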